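(Readings and results were computed on assumed constants, noise included.)

Percent of the starting material charged was the unit I read these flasks in: a step first order in starting material integrates to an exponential, [starting material] over its charge falling as exp(−kt) with k its rate constant, and no concentration is left in that curve.

| setting | elm | ash | grey | teal | red | green | ochre |
|---|---|---|---|---|---|---|---|
| starting material | 0.036 M | 0.58 M | 0.050 M | 0.10 M | 0.20 M | 0.40 M | 0.80 M |
| coupling partner | 0.13 M | 0.13 M | 0.130 M | 0.130 M | 0.130 M | 0.130 M | 0.130 M |
| capture agent | 0.010 M | 0.010 M | 0.0100 M | 0.0100 M | 0.0100 M | 0.0100 M | 0.0100 M |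
| remark | run made earlier | run made earlier |  |  |  |  |  |
| time |  |  | 4.0 h | 4.0 h | 4.0 h | 4.0 h | 4.0 h |

| run | time / h | target / % | starting material / % |
|---|---|---|---|
| elm | 0.333 | 0 | 20.0 |
| elm | 0.500 | 1.1 | 18.8 |
| elm | 0.833 | 1.1 | 16.0 |
| elm | 1.33 | 3.0 | 13.3 |
| elm | 2.50 | 6.1 | 9.1 |
| elm | 4.00 | 11.0 | 6.1 |
| ash | 0.333 | 0.2 | 20.9 |
| ash | 0.500 | 0.9 | 18.5 |
| ash | 0.833 | 1.1 | 16.5 |
| ash | 1.33 | 1.6 | 14.5 |
| ash | 2.50 | 7.4 | 10.8 |
| ash | 4.00 | 11.7 | 7.4 |

(readings scatter by 0.5 percentage points)

- "hardly changes" means that all values lie within two and a half points (for a concentration: within two and a half percent of the largest)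

* amount of target at the end, in percent of the starting material charged for grey, teal, red, green, ochre, in this order
* how the row runs (hardly changes / falls all the way / rises all the way / falls, then rises / rises, then falls)

The bench rule follows from that: if the percent curves of two charges lie on each other, read a new charge off them. Ash was charged 16.1 times as strongly as elm, and at 4.00 h the target read 11.0 % in elm and 11.7 % in ash, a gap of 0.7 percentage points with a scatter of 0.5 points on each reading.

The rule stops where a reagent is charged at fixed molarity, since its capacity in this unit moves with the charge. So I took the capture ceiling, the limiting-reagent yield of capture: [capture agent] charged over [starting material] charged, counted one to one, which is 20.0 % in grey. The same ratio was 27.8 % in elm and 1.72 % in ash, so the earlier runs had already spanned 26 points of ceiling for that small gap in target. Ochre lies 1.38 times beyond ash in charge, but its ceiling of 1.25 % is a step of just 0.47 points below ash. Read from the two runs, the ratio of the target gap to the span of ceiling was 0.0269, which gave the row a rise of about 0.5 points from grey to ochre. That ratio rests on a gap of 0.7 points between two readings, each with a scatter of 0.5 points, and I expected a row that hardly changes.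

The forecast gave 11.3 % at each point, hardly changes, on the grounds that the scheme “behaves as first order in starting material”. It kept the row level where my slope tilted it slightly upward.

The row came out at 11.4 %, 11.6 %, 11.9 %, 12.1 % and 12.3 %: hardly changes.

    intermediate A ⇌ intermediate B (K = 0.430, k = 4.98 × 10⁻⁴ s⁻¹)
    intermediate C → target (k = 1.03 × 10⁻⁴ s⁻¹)
    starting material → intermediate C (k = 1.44 × 10⁻⁴ s⁻¹)
    capture agent + intermediate B → trapped intermediate (k = 0.0126 M⁻¹ s⁻¹)
    intermediate B → intermediate D (k = 1.89 × 10⁻⁴ s⁻¹)
    starting material ⇌ intermediate A (K = 2.80, k = 0.00881 s⁻¹)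
    intermediate D → intermediate C (k = 2.57 × 10⁻⁴ s⁻¹)
    intermediate C ⇌ intermediate E (K = 24.0, k = 3.10 × 10⁻⁴ s⁻¹)

In grey, 35 % of the capture agent was left at 4.00 h. On the capture ceiling of 20.0 %, that puts 13.0 % of the charge in trapped form, and the trapped intermediate stood at 12.9 %. Ochre, with its ceiling of 1.25 %, held 1.25 % of trapped intermediate with capture agent at 0 %.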